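Everything rests on cutting ring D (C11–C16) at C12–C13 and C14–C15. The key step exploits the 1,3-relationship in ring D between the gem-dimethyl carbon C14 and the ring-fusion carbon C16, flanked by the methyl-bearing C11: a one-pot Michael/aldol (Robinson-type) annulation of tert-butyl acetoacetate (C13, C14 and one C14 methyl) with methyl isopropenyl ketone (C12, C11 with its methyl, C16, C15) forges both bonds and delivers ring D as the C16 enone. The precursor is just these two achiral building blocks. An auxiliary-controlled second Robinson annulation and a reductive alkylation then give the trans-fused CD decalin, an achiral cyclopentenyl unit is added at C7, and ring B is closed last by McMurry coupling at C1=C2.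

Key step: step 1

Remark: locants C1–C19 are the skeletal carbons in the order in which they occur in the target SMILES (methyl carbons not counted); ring A = C2–C6, ring B = C1, C2, C6, C7, C8, C17, C18, C19, ring C = C8–C11, C16, C17, ring D = C11–C16; β is the face of the C11 methyl group, α the opposite face.

Step 1
Reactants: 1 tert-butyl 3-oxobutanoate; 2 3-methylbut-3-en-2-one
Product: 5 3,6-dimethylcyclohex-2-en-1-one (racemic), via Michael adduct 3 (not isolated), via cyclohexenone ester 4 (not isolated)
Conditions: KOt-Bu (10 mol %), t-BuOH, 0 → 80 °C; then TsOH·H2O (20 mol %), toluene, 110 °C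
Reagents that add atoms: none
Why: Base-catalysed Michael addition of the acetoacetate α-carbon (future C13) to the CH2 terminus of the enone (future C12) gives 1,5-diketone 3; the methyl group of the enone-derived acetyl (future C15) then adds to the acetoacetate ketone (future C14) in an intramolecular aldol condensation to 4, and acid removes the tert-butyl ester by loss of isobutene and decarboxylation of the vinylogous β-keto acid. The closest known reaction type is the Robinson annulation in its acetoacetate (Hagemann's ester) variant. Ring D is closed by a 6-(enolendo)-exo-trig aldol addition followed by dehydration. No permanent stereocentre is set: C11 is formed racemic and stays epimerizable until step 4. The step needs aldol regioselectivity (C15 onto C14, not the acetoacetate methyl onto C16); this should be secured by cyclizing while the ester is still in place, where this mode is the established one and the alternative acceptor C16 is α-branched.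

Step 2
Reactants: 5 3,6-dimethylcyclohex-2-en-1-one
Product: 6 2,5,5-trimethylcyclohexan-1-one (racemic)
Conditions: MeMgBr, CuI (10 mol %), THF, −20 °C; aqueous work-up
Reagents that add atoms: methylmagnesium bromide (C[Mg]Br)
Why: Copper-catalysed conjugate addition of the methyl Grignard reagent to the β-methyl enone should complete the C14 gem-dimethyl group; no new stereocentre is formed.

Step 3
Reactants: 6 2,5,5-trimethylcyclohexan-1-one; 7 (R)-1-phenylethan-1-amine
Product: 8 N-[(R)-1-phenylethyl]imine of 6
Conditions: TsOH (cat.), toluene, reflux, Dean–Stark trap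
Reagents that add atoms: none
Why: Acid-catalysed condensation should give the ketimine, whose more substituted secondary enamine tautomer (C11=C16) is the nucleophile of the next step; C11 stays stereolabile.

Step 4
Reactants: 8 N-[(R)-1-phenylethyl]imine of 6; 9 but-3-en-2-one
Product: 12 (S)-4a,7,7-trimethyl-4,4a,5,6,7,8-hexahydronaphthalen-2(3H)-one, via Michael adduct imine 10 (not isolated), via diketone 11 (not isolated)
Conditions: 9, THF, 40 °C; 10 % aq. AcOH, 20 °C; then NaOMe (30 mol %), MeOH, 60 °C
Reagents that add atoms: none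
Why: Deracemizing Michael addition of the chiral secondary enamine through a compact aza-ene-like transition state, attack occurring anti to the phenyl group of the (R)-auxiliary, should set the quaternary C11 as (S); hydrolysis and base-mediated aldol condensation (Robinson annulation) then close ring C, leaving C8 as the enone carbonyl.

Step 5
Reactants: 12 (S)-4a,7,7-trimethyl-4,4a,5,6,7,8-hexahydronaphthalen-2(3H)-one; 13 2-(2-bromoethyl)-2-methyl-1,3-dioxolane
Product: 15 (1S,4aS,8aS)-4a,7,7-trimethyl-1-[2-(2-methyl-1,3-dioxolan-2-yl)ethyl]octahydronaphthalen-2(1H)-one, via lithium enolate 14 (not isolated)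
Conditions: Li, liquid NH3, THF, t-BuOH (1 equiv), −78 °C; NH3 evaporated; 13, HMPA, THF, −20 → 20 °C; H2O
Reagents that add atoms: none
Why: Birch-type reductive alkylation: axial protonation at C16 of the reduced enone should give the trans ring fusion (H16 anti to the C11 methyl), and the regiospecific enolate 14 is alkylated at C17 from the α-face, so the C18–C19–C1 chain ends equatorial (the thermodynamic, epimerizable position).

Step 6
Reactants: 15 trans-decalone bearing the ketal side chain
Product: 17 C8 enol triflate of 15 (C8=C9), via lithium enolate 16 (not isolated)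
Conditions: LiN(i-Pr)2, THF, −78 °C; PhNTf2, −78 → 0 °C
Reagents that add atoms: N-phenylbis(trifluoromethanesulfonimide) (O=S(=O)(N(c1ccccc1)S(=O)(=O)C(F)(F)F)C(F)(F)F)
Why: Kinetic deprotonation by the hindered amide base should occur at the unsubstituted α-carbon C9 rather than at the substituted C17, and O-sulfonylation of enolate 16 gives the enol triflate; no stereocentre is touched.

Step 7
Reactants: 17 C8 enol triflate
Product: 18 C8 hydroxymethyl alkene (C7 as CH2OH on C8; C8=C9)
Conditions: Bu3SnCH2OH, Pd(PPh3)4 (5 mol %), LiCl, 1,4-dioxane, 100 °C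
Reagents that add atoms: (tributylstannyl)methanol (CCCC[Sn](CCCC)(CCCC)CO)
Why: Stille coupling of the enol triflate with the hydroxymethylstannane should install C7 on C8 without affecting the ketal.

Step 8
Reactants: 18 C8 hydroxymethyl alkene
Product: 20 8α-methyl-8β-(hydroxymethyl) trans-decalin (C8 quaternary), via sulfonyl hydrazide 19 (not isolated)
Conditions: 2,4,6-trimethylbenzenesulfonohydrazide, aq. CH2O, Fe(acac)3 (30 mol %), PhSiH3, THF/MeOH, 20 °C; then MeOH, 60 °C
Reagents that add atoms: formaldehyde (C=O)
Why: Iron-hydride hydrogen-atom-transfer (Mukaiyama-type) hydromethylation: Markovnikov hydrogen-atom transfer to C9 gives the tertiary C8 radical, which should add to the formaldehyde sulfonylhydrazone by axial (α-face) attack so that the CH2OH group stays equatorial, and warming in methanol expels sulfinate and N2 from 19 to leave the axial 8α-methyl group.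

Step 9
Reactants: 20 8α-methyl-8β-(hydroxymethyl) trans-decalin
Product: 21 C7 aldehyde of 20
Conditions: Dess–Martin periodinane, pyridine, CH2Cl2, 0 → 20 °C
Reagents that add atoms: none
Why: Dess–Martin oxidation of the neopentyl primary alcohol should give the non-enolizable aldehyde, pyridine buffering the acetic acid to spare the ketal.

Step 10
Reactants: 22 2-bromo-3-methylcyclopent-2-en-1-one
Product: 23 6-bromo-7-methyl-1,4-dioxaspiro[4.4]non-6-ene
Conditions: HOCH2CH2OH, TsOH (cat.), benzene, reflux, Dean–Stark trap
Reagents that add atoms: ethane-1,2-diol (OCCO)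
Why: Acid-catalysed ketalization masks the enone carbonyl (future C2) so that the vinyl bromide can be lithiated, the bromine substituent keeping the double bond in place.

Step 11
Reactants: 21 C7 aldehyde; 23 6-bromo-7-methyl-1,4-dioxaspiro[4.4]non-6-ene
Product: 25 C7 epimeric allylic alcohols, via vinyllithium 24 (not isolated)
Conditions: 23, n-BuLi, THF, −78 °C; then 21, −78 → −20 °C; H2O
Reagents that add atoms: none
Why: Bromine–lithium exchange on 23 gives vinyllithium 24, which should add to the aldehyde to form the C6–C7 bond; the C7 epimers are not separated because this stereocentre is reset in steps 12 and 13.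

Step 12
Reactants: 25 C7 epimeric allylic alcohols
Product: 26 C7 enone (C7 ketone conjugated to C6=C5)
Conditions: Dess–Martin periodinane, pyridine, CH2Cl2, 20 °C
Reagents that add atoms: none
Why: Dess–Martin oxidation of the hindered allylic alcohol should converge both C7 epimers on one enone.

Step 13
Reactants: 26 C7 enone
Product: 27 allylic alcohol of target C7 configuration
Conditions: LiAlH4, Et2O, −78 °C; aq. NaOH work-up
Reagents that add atoms: none
Why: 1,2-Reduction by the small hydride donor under Felkin–Anh-type control by the quaternary C8 (hydride anti to the C17 branch, passing the axial methyl group) should give the C7 configuration of the target, the epimer of the adduct that the same model predicts for step 11.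

Step 14
Reactants: 27 allylic alcohol of target C7 configuration
Product: 28 saturated alcohol (H5/H6 cis)
Conditions: [Ir(cod)(PCy3)(py)]PF6 (10 mol %), H2 (50 bar), CH2Cl2, 20 °C
Reagents that add atoms: none
Why: Hydroxyl-directed hydrogenation: when C7–H eclipses the tetrasubstituted alkene (allylic 1,3-strain against the C5 methyl), the iridium bound to the hydroxyl should deliver both hydrogens syn to the face away from C8, which sets C5 and C6 in the relative configuration of the target.

Step 15
Reactants: 28 saturated alcohol
Product: 29 C7 tert-butyldimethylsilyl ether of 28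
Conditions: TBSOTf, 2,6-lutidine, CH2Cl2, 0 °C
Reagents that add atoms: tert-butyldimethylsilyl trifluoromethanesulfonate (CC(C)(C)[Si](C)(C)OS(=O)(=O)C(F)(F)F)
Why: The silyl triflate should silylate the hindered secondary alcohol, which must be masked so that the β-hydroxy ketone of the next steps cannot undergo retro-aldol cleavage or elimination.

Step 16
Reactants: 29 bis-dioxolane silyl ether
Product: 30 diketone (C1 methyl ketone; C2 cyclopentanone)
Conditions: PPTS (cat.), acetone/H2O, 50 °C
Reagents that add atoms: water (O)
Why: Mild acid-catalysed ketal hydrolysis should free both ketones while leaving the hindered silyl ether and the C6 stereocentre (α to the C2 ketone) untouched.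

Step 17
Reactants: 30 diketone
Product: 31 C7 tert-butyldimethylsilyl ether of the target
Conditions: TiCl3(DME)1.5, Zn(Cu), DME, reflux, slow addition at high dilution
Reagents that add atoms: none
Why: Intramolecular McMurry coupling should join the ketone carbons C1 and C2 into the tetrasubstituted alkene and close the eight-membered ring B; the alkene can only be cis within the ring, and no stereocentre is formed.

Step 18
Reactants: 31 silyl ether of the target
Product: 32 CNP0399382.1
Conditions: TBAF, THF, 50 °C; H2O
Reagents that add atoms: none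
Why: Fluoride cleavage of the silyl ether should liberate the C7 alcohol without touching the tetrasubstituted alkene.

Compound list
1 | tert-butyl 3-oxobutanoate | CC(=O)CC(=O)OC(C)(C)C | starting material
2 | 3-methylbut-3-en-2-one | CC(=C)C(C)=O | starting material
3 | tert-butyl 2-acetyl-4-methyl-5-oxohexanoate (Michael adduct) | CC(=O)C(CC(C)C(C)=O)C(=O)OC(C)(C)C | intermediate
4 | tert-butyl 2,5-dimethyl-4-oxocyclohex-2-ene-1-carboxylate | CC1=CC(=O)C(C)CC1C(=O)OC(C)(C)C | intermediate
5 | 3,6-dimethylcyclohex-2-en-1-one (racemic) | CC1=CC(=O)C(C)CC1 | intermediate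
6 | 2,5,5-trimethylcyclohexan-1-one (racemic) | CC1CCC(C)(C)CC1=O | intermediate
7 | (R)-1-phenylethan-1-amine | C[C@@H](N)c1ccccc1 | starting material
8 | N-[(R)-1-phenylethyl]imine of 2,5,5-trimethylcyclohexan-1-one | C[C@@H](N=C1CC(C)(C)CCC1C)c1ccccc1 | intermediate
9 | but-3-en-2-one | CC(=O)C=C | starting material
10 | N-[(R)-1-phenylethyl]imine of (S)-2,5,5-trimethyl-2-(3-oxobutyl)cyclohexan-1-one | CC(=O)CC[C@]1(C)CCC(C)(C)CC1=N[C@H](C)c1ccccc1 | intermediate
11 | (S)-2,5,5-trimethyl-2-(3-oxobutyl)cyclohexan-1-one | CC(=O)CC[C@]1(C)CCC(C)(C)CC1=O | intermediate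
12 | (S)-4a,7,7-trimethyl-4,4a,5,6,7,8-hexahydronaphthalen-2(3H)-one | CC1(C)CC[C@@]2(C)CCC(=O)C=C2C1 | intermediate
13 | 2-(2-bromoethyl)-2-methyl-1,3-dioxolane | CC1(CCBr)OCCO1 | starting material
14 | lithium enolate of the trans-fused decalone (C8–OLi, C8=C17; 11β-CH3, 16α-H) | [Li]OC1=C[C@@H]2CC(C)(C)CC[C@@]2(C)CC1 | intermediate
15 | (1S,4aS,8aS)-4a,7,7-trimethyl-1-[2-(2-methyl-1,3-dioxolan-2-yl)ethyl]octahydronaphthalen-2(1H)-one (C8 ketone; 11β-CH3, 16α-H, 17β-H) | CC1(OCCO1)CC[C@@H]2C(=O)CC[C@]3(C)CCC(C)(C)C[C@H]32 | intermediate
16 | lithium enolate of 15 (C8–OLi, C8=C9) | CC1(OCCO1)CC[C@@H]2C(O[Li])=CC[C@]3(C)CCC(C)(C)C[C@H]32 | intermediate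
17 | enol triflate of 15 (C8–OSO2CF3, C8=C9) | CC1(OCCO1)CC[C@@H]2C(OS(=O)(=O)C(F)(F)F)=CC[C@]3(C)CCC(C)(C)C[C@H]32 | intermediate
18 | C8 hydroxymethyl alkene (C7 as CH2OH on C8; C8=C9) | CC1(OCCO1)CC[C@@H]2C(CO)=CC[C@]3(C)CCC(C)(C)C[C@H]32 | intermediate
19 | N'-alkyl 2,4,6-trimethylbenzenesulfonohydrazide (C8–CH2–NH–NH–SO2Ar, C8β-CH2OH) | CC1(OCCO1)CC[C@@H]2[C@@](CNNS(=O)(=O)c4c(C)cc(C)cc4C)(CO)CC[C@]3(C)CCC(C)(C)C[C@H]32 | intermediate
20 | 8α-methyl-8β-(hydroxymethyl) trans-decalin bearing the C17 ketal side chain | CC1(OCCO1)CC[C@@H]2[C@@](C)(CO)CC[C@]3(C)CCC(C)(C)C[C@H]32 | intermediate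
21 | C7 aldehyde (8α-methyl-8β-formyl) | CC1(OCCO1)CC[C@@H]2[C@@](C)(C=O)CC[C@]3(C)CCC(C)(C)C[C@H]32 | intermediate
22 | 2-bromo-3-methylcyclopent-2-en-1-one | CC1=C(Br)C(=O)CC1 | starting material
23 | 6-bromo-7-methyl-1,4-dioxaspiro[4.4]non-6-ene | CC1=C(Br)C2(CC1)OCCO2 | intermediate
24 | (7-methyl-1,4-dioxaspiro[4.4]non-6-en-6-yl)lithium | CC1=C([Li])C2(CC1)OCCO2 | intermediate
25 | C7 epimeric allylic alcohols (C7–OH, C6=C5, C2 dioxolane) | CC1(OCCO1)CC[C@@H]2[C@@](C)(C(O)C4=C(C)CCC45OCCO5)CC[C@]3(C)CCC(C)(C)C[C@H]32 | intermediate
26 | C7 enone (C7 ketone, C6=C5, C2 dioxolane) | CC1(OCCO1)CC[C@@H]2[C@@](C)(C(=O)C4=C(C)CCC45OCCO5)CC[C@]3(C)CCC(C)(C)C[C@H]32 | intermediate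
27 | allylic alcohol of target C7 configuration | CC1(OCCO1)CC[C@@H]2[C@@](C)([C@H](O)C4=C(C)CCC45OCCO5)CC[C@]3(C)CCC(C)(C)C[C@H]32 | intermediate
28 | saturated alcohol (H5/H6 cis, C7–OH, two dioxolanes) | CC1(OCCO1)CC[C@@H]2[C@@](C)([C@H](O)[C@H]4[C@@H](C)CCC45OCCO5)CC[C@]3(C)CCC(C)(C)C[C@H]32 | intermediate
29 | C7 tert-butyldimethylsilyl ether of 28 | CC1(OCCO1)CC[C@@H]2[C@@](C)([C@H](O[Si](C)(C)C(C)(C)C)[C@H]4[C@@H](C)CCC45OCCO5)CC[C@]3(C)CCC(C)(C)C[C@H]32 | intermediate
30 | diketone (C1 methyl ketone, C2 cyclopentanone, C7–OTBS) | CC(=O)CC[C@@H]2[C@@](C)([C@H](O[Si](C)(C)C(C)(C)C)[C@H]4[C@@H](C)CCC4=O)CC[C@]3(C)CCC(C)(C)C[C@H]32 | intermediate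
31 | C7 tert-butyldimethylsilyl ether of the target | C/C1=C2\CC[C@H](C)[C@@H]2[C@@H](O[Si](C)(C)C(C)(C)C)[C@@]2(C)CC[C@]3(C)CCC(C)(C)C[C@H]3[C@@H]2CC1 | intermediate
32 | CNP0399382.1 (5β-H, 6β-H, 7β-OH, 8α-CH3, 11β-CH3, 16α-H, 17β-H) | C/C1=C2\CC[C@H](C)[C@@H]2[C@@H](O)[C@@]2(C)CC[C@]3(C)CCC(C)(C)C[C@H]3[C@@H]2CC1 | target

Total step count: 18. Longest linear sequence: 17 steps (steps 1–9 and 11–18).

Steps most likely to fail

Step 17. Oligomerization may outrun closure of the eight-membered ring, and the hot Lewis-acidic medium may eliminate the β-silyloxy group or epimerize C6. The fallback separates C–C bond formation from deoxygenation. Setting out from 30, SmI2 in THF/HMPA at −78 → 0 °C should effect an intramolecular pinacol coupling to the cis-1,2-diol F1. Thiocarbonyldiimidazole and DMAP in hot toluene should convert it into the cyclic thiocarbonate F2. Corey–Hopkins fragmentation by 1,3-dimethyl-2-phenyl-1,3,2-diazaphospholidine at 40 °C then comes back to the route at 31.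

Step 8. The C8 radical may be trapped with poor facial selectivity, or be reduced instead of forming the C–C bond. The fallback delivers the methyl carbon by a concerted, face-selective cycloaddition. Setting out from 18, hydroxyl-assisted Simmons–Smith cyclopropanation (Et2Zn, CH2I2, CH2Cl2, 0 °C) should occur on the α-face, away from the axial C11 methyl group, to give the cyclopropylmethanol F3. Hydrogenolysis (H2, PtO2, AcOH/EtOAc) of the least substituted cyclopropane bond (C9–CH2) then comes back to the route at 20.

Step 13. Hydride delivery to the ketone between a quaternary carbon and a tetrasubstituted alkene may show poor facial selectivity, since the methyl and CH2 substituents on C8 differ little in size. The fallback replaces substrate control by reagent control. Setting out from 26, oxazaborolidine-catalysed borane reduction (CBS reduction, the catalyst enantiomer matched to the required face and the alkenyl group acting as the large substituent) comes back to the route at 27; this fallback makes no new compound (F0).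

Further compounds
F1 | step 17 | cis-1,2-diol from pinacol coupling of 30 (C1–OH, C2–OH, C7–OTBS) | CC1(O)C2(O)CC[C@H](C)[C@@H]2[C@@H](O[Si](C)(C)C(C)(C)C)[C@@]2(C)CC[C@]3(C)CCC(C)(C)C[C@H]3[C@@H]2CC1
F2 | step 17 | cyclic thiocarbonate of F1 | CC16OC(=S)OC62CC[C@H](C)[C@@H]2[C@@H](O[Si](C)(C)C(C)(C)C)[C@@]2(C)CC[C@]3(C)CCC(C)(C)C[C@H]3[C@@H]2CC1
F3 | step 8 | cyclopropylmethanol (CH2 bridging C8 and C9 on the α-face, C8β-CH2OH) | CC1(OCCO1)CC[C@@H]2[C@]4(CO)C[C@@H]4C[C@]3(C)CCC(C)(C)C[C@H]32
F0 | step 13 | none | none
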